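**Strategy.** The route rests on disconnecting the bond between C2 of the chromanone (ring C) and the carbon of ring B that lies ortho to one phenolic oxygen and para to the other. C2 is the β-carbon of a chromone enone (O1–C2=C3–C4=O), so the bond is made by an enantioselective palladium-catalysed conjugate addition of an arylboronic acid to 7-hydroxychromone. The boronic acid is the complete all-trans methylcyclohexene core, assembled beforehand by an exo-selective, borate-catalysed asymmetric Diels–Alder reaction of a 2'-hydroxychalcone with a bromo-aryl diene; the bromine marks the ring B carbon. One operation thus unites both halves and sets the C2 stereocentre under catalyst control.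

Key step: step 8

Assumption: the sense of induction of the two chiral catalysts is assigned by analogy with their parent reactions ((S)-VANOL borate to the (1R,2R,6S) adduct, (R)-t-BuPyOx to the (2S)-chromanone); should either sense be found opposite, the antipodal ligand is used with no other change.

**Step 1**
Reactants: 1 5-bromo-2,4-dihydroxybenzaldehyde
Product: 2 5-bromo-2,4-bis(methoxymethoxy)benzaldehyde
Conditions: NaH, MOMCl, DMF, 0 °C to rt
Reagents that add atoms: chloromethyl methyl ether (MOMCl), COCCl
Why: Williamson-type O-alkylation of both sodium phenoxides by the reactive α-chloro ether should protect both hydroxyls, the aldehyde and the aryl bromide being inert.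

**Step 2**
Reactants: 2 5-bromo-2,4-bis(methoxymethoxy)benzaldehyde; 3 diethyl (2-methylallyl)phosphonate
Product: 4 1-bromo-2,4-bis(methoxymethoxy)-5-[(1E)-3-methylbuta-1,3-dien-1-yl]benzene
Conditions: 3, n-BuLi, THF, −78 °C; then 2, HMPA, −78 °C to rt
Reagents that add atoms: none
Why: Horner–Wadsworth–Emmons olefination with the lithiated allylic phosphonate (α-attack on the aldehyde, then syn-elimination of lithium diethyl phosphate) should give the conjugated diene with (E) geometry from reversible addition, and the phosphonate is fully deprotonated before the aldehyde is added so that no n-BuLi remains to attack the aryl bromide.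

**Step 3**
Reactants: 5 1-(2,4-dihydroxyphenyl)ethan-1-one
Product: 6 1-[2-hydroxy-4-(methoxymethoxy)phenyl]ethan-1-one
Conditions: MOMCl (1.1 equiv), K2CO3, acetone, rt
Reagents that add atoms: chloromethyl methyl ether (MOMCl), COCCl
Why: The 2-hydroxyl is held in a hydrogen bond to the ketone, so mild base should alkylate only the 4-hydroxyl (chemoselective Williamson etherification).

**Step 4**
Reactants: 7 2,4-dihydroxybenzaldehyde
Product: 8 2,4-bis(methoxymethoxy)benzaldehyde
Conditions: NaH, MOMCl, DMF, 0 °C to rt
Reagents that add atoms: chloromethyl methyl ether (MOMCl), COCCl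
Why: Double Williamson-type O-alkylation as in step 1 should protect both phenols.

**Step 5**
Reactants: 6 1-[2-hydroxy-4-(methoxymethoxy)phenyl]ethan-1-one; 8 2,4-bis(methoxymethoxy)benzaldehyde
Product: 9 (2E)-3-[2,4-bis(methoxymethoxy)phenyl]-1-[2-hydroxy-4-(methoxymethoxy)phenyl]prop-2-en-1-one
Conditions: KOH, EtOH/H2O, rt; then AcOH to pH 6
Reagents that add atoms: none
Why: Claisen–Schmidt condensation (enolate addition to the non-enolisable aldehyde, then E1cB dehydration) should give the conjugated (E)-enone, with the MOM ethers stable to hydroxide and the free 2'-hydroxyl kept for step 6.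

**Step 6**
Reactants: 4 1-bromo-2,4-bis(methoxymethoxy)-5-[(1E)-3-methylbuta-1,3-dien-1-yl]benzene; 9 the 2'-hydroxychalcone
Product: 10 [(1R,2R,6S)-2-[5-bromo-2,4-bis(methoxymethoxy)phenyl]-6-[2,4-bis(methoxymethoxy)phenyl]-4-methylcyclohex-3-en-1-yl][2-hydroxy-4-(methoxymethoxy)phenyl]methanone (all-trans, exo adduct)
Conditions: B(OPh)3 (30 mol%), (S)-VANOL (30 mol%), 4 Å MS, PhCF3, rt; then 9 and 4 (1.5 equiv), rt to 40 °C
Reagents that add atoms: none
Why: In this asymmetric Diels–Alder reaction the 2'-hydroxychalcone should bind boron through phenoxide and carbonyl oxygen to give a tetracoordinate chiral borate that activates the enone and shields one face, the aryl-bearing diene terminus bonding to the α-carbon (ortho rule, methyl para to the aroyl group), the trans relation of aroyl and aryl following from the (E)-enone, the exo transition state placing the diene aryl trans to the aroyl group, and the ligand setting the absolute configuration (1R,2R,6S).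

**Step 7**
Reactants: 10 the all-trans aryl bromide
Product: 11 {5-[(1R,5S,6R)-5-[2,4-bis(methoxymethoxy)phenyl]-6-[2-hydroxy-4-(methoxymethoxy)benzoyl]-3-methylcyclohex-2-en-1-yl]-2,4-bis(methoxymethoxy)phenyl}boronic acid
Conditions: B2(OH)4, Pd(OAc)2 (5 mol%), XPhos (10 mol%), KOAc, EtOH, 80 °C
Reagents that add atoms: tetrahydroxydiboron, OB(O)B(O)O
Why: Miyaura borylation (oxidative addition of zerovalent palladium into the C–Br bond, acetate-assisted transmetalation with the diboron reagent, reductive elimination) should give the arylboronic acid directly, with ketone, chelated phenol, alkene and MOM ethers inert.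

**Step 8**
Reactants: 11 the arylboronic acid; 12 7-hydroxy-4H-chromen-4-one (3 equiv)
Product: 13 (2S)-2-{5-[(1R,5S,6R)-5-[2,4-bis(methoxymethoxy)phenyl]-6-[2-hydroxy-4-(methoxymethoxy)benzoyl]-3-methylcyclohex-2-en-1-yl]-2,4-bis(methoxymethoxy)phenyl}-7-hydroxy-2,3-dihydro-4H-chromen-4-one (penta-MOM ether of guangsangon N)
Conditions: Pd(OCOCF3)2 (10 mol%), (R)-t-BuPyOx (12 mol%), NH4PF6 (30 mol%), H2O (5 equiv), ClCH2CH2Cl, 60 °C
Reagents that add atoms: none
Why: Transmetalation of 11 to the cationic divalent palladium–(R)-t-BuPyOx complex should give an aryl–palladium species that binds the C2=C3 bond of 12 and undergoes enantiodetermining migratory insertion, placing the aryl group on C2 and palladium on C3 as its enolate, which water protonates to release 13 and return the catalyst without change of oxidation state. The closest known reaction type is the palladium/pyridine-oxazoline-catalysed asymmetric conjugate addition of arylboronic acids to chromones and cyclic enones. No ring is closed, since ring C is already present in 12 and only the exocyclic C2–aryl bond is formed. The new C2 stereocentre is set by the ligand, whose tert-butyl group blocks one enone face, and because the three cyclohexene stereocentres sit on a remote substituent meta to boron the outcome should be pure catalyst control, (2S) with the (R)-ligand. The step needs chemoselectivity for the chromone over the hindered trisubstituted ring alkene and over protodeboronation, which the non-redox cycle, the excess of 12 and the moderate temperature should secure, while the site on ring B is fixed by the position of boron. The free phenols of both partners should be tolerated by this aqueous system, and any loss of MOM groups is harmless because step 9 removes them.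

**Step 9**
Reactants: 13 the penta-MOM ether
Product: 14 guangsangon N, (2S)-2-{5-[(1R,5S,6R)-6-(2,4-dihydroxybenzoyl)-5-(2,4-dihydroxyphenyl)-3-methylcyclohex-2-en-1-yl]-2,4-dihydroxyphenyl}-7-hydroxy-2,3-dihydro-4H-chromen-4-one
Conditions: HCl (3 M aq., ca. 10 equiv), MeOH/THF, 0 °C to rt, Ar
Reagents that add atoms: none
Why: Acid-catalysed acetal exchange with methanol should remove the five aryl MOM ethers as dimethoxymethane, mild acid being chosen because base would open and racemise the (2S)-chromanone, while the trisubstituted alkene and the all-trans ketone are not expected to react at room temperature.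

**Compound list**
1 | 5-bromo-2,4-dihydroxybenzaldehyde | O=Cc1cc(Br)c(O)cc1O | starting material
2 | 5-bromo-2,4-bis(methoxymethoxy)benzaldehyde | O=Cc1cc(Br)c(OCOC)cc1OCOC | intermediate
3 | diethyl (2-methylallyl)phosphonate | CCOP(=O)(CC(C)=C)OCC | starting material
4 | 1-bromo-2,4-bis(methoxymethoxy)-5-[(1E)-3-methylbuta-1,3-dien-1-yl]benzene | C=C(C)/C=C/c1cc(Br)c(OCOC)cc1OCOC | intermediate
5 | 1-(2,4-dihydroxyphenyl)ethan-1-one | CC(=O)c1ccc(O)cc1O | starting material
6 | 1-[2-hydroxy-4-(methoxymethoxy)phenyl]ethan-1-one | CC(=O)c1ccc(OCOC)cc1O | intermediate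
7 | 2,4-dihydroxybenzaldehyde | O=Cc1ccc(O)cc1O | starting material
8 | 2,4-bis(methoxymethoxy)benzaldehyde | O=Cc1ccc(OCOC)cc1OCOC | intermediate
9 | (2E)-3-[2,4-bis(methoxymethoxy)phenyl]-1-[2-hydroxy-4-(methoxymethoxy)phenyl]prop-2-en-1-one | O=C(/C=C/c1ccc(OCOC)cc1OCOC)c1ccc(OCOC)cc1O | intermediate
10 | [(1R,2R,6S)-2-[5-bromo-2,4-bis(methoxymethoxy)phenyl]-6-[2,4-bis(methoxymethoxy)phenyl]-4-methylcyclohex-3-en-1-yl][2-hydroxy-4-(methoxymethoxy)phenyl]methanone | CC1=C[C@@H](c2cc(Br)c(OCOC)cc2OCOC)[C@H](C(=O)c2ccc(OCOC)cc2O)[C@@H](c2ccc(OCOC)cc2OCOC)C1 | intermediate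
11 | {5-[(1R,5S,6R)-5-[2,4-bis(methoxymethoxy)phenyl]-6-[2-hydroxy-4-(methoxymethoxy)benzoyl]-3-methylcyclohex-2-en-1-yl]-2,4-bis(methoxymethoxy)phenyl}boronic acid | CC1=C[C@@H](c2cc(B(O)O)c(OCOC)cc2OCOC)[C@H](C(=O)c2ccc(OCOC)cc2O)[C@@H](c2ccc(OCOC)cc2OCOC)C1 | intermediate
12 | 7-hydroxy-4H-chromen-4-one | O=c1ccoc2cc(O)ccc12 | starting material
13 | penta-MOM ether of guangsangon N, (2S)-chromanone on the (1R,5S,6R)-cyclohexene | CC1=C[C@@H](c2cc([C@@H]3CC(=O)c4ccc(O)cc4O3)c(OCOC)cc2OCOC)[C@H](C(=O)c2ccc(OCOC)cc2O)[C@@H](c2ccc(OCOC)cc2OCOC)C1 | intermediate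
14 | guangsangon N | CC1=C[C@@H](c2cc([C@@H]3CC(=O)c4ccc(O)cc4O3)c(O)cc2O)[C@H](C(=O)c2ccc(O)cc2O)[C@@H](c2ccc(O)cc2O)C1 | target

**Step count.** Total: 9 steps. Longest linear sequence: 6 steps (1 → 2 → 4 → 10 → 11 → 13 → 14).

**Steps most likely to fail**

Step 8. Protodeboronation of the electron-rich, ortho-alkoxy arylboronic acid may outrun a slow transmetalation and carbopalladation of this hindered fragment, so that the boron handle is lost before the C2–aryl bond forms. The fallback gives up the conjugate arylation and builds ring C on the aryl group by the classical chalcone route. It sets out from bromide 10. Palladium-catalysed reductive carbonylation (Pd(OAc)2, di(1-adamantyl)-n-butylphosphine, TMEDA, CO/H2, toluene, 100 °C) should give the aryl aldehyde F1. Claisen–Schmidt condensation of F1 with acetophenone 6 (KOH, EtOH, rt) should give the 2'-hydroxychalcone F2. Intramolecular oxa-Michael addition (NaOAc, EtOH, reflux) should then close the chromanone as the (2S) hexa-MOM chromanone F3 together with its (2R) epimer F4; the two are diastereomers and should be separable by chromatography, and F4 is re-equilibrated under the same conditions. F3 is deprotected under the conditions of step 9, so the fallback comes back to the route at 14. Catalyst control at C2 is replaced here by separation and recycling.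

Step 6. Turnover of the chiral borate may be slow with the hindered bromo diene (the chelating adduct can hold the boron), and exo or facial selectivity may erode. The fallback uses a thermal cycloaddition with the resolution deferred to the asymmetric key step. It sets out from 4 and 9. Heating in toluene (sealed tube, 165 °C, BHT), which relies only on the hydrogen-bond-activated enone, should give the all-trans adduct as a racemate after chromatographic removal of the cis,trans isomers, that is 10 together with its enantiomer F5. The racemate is carried through step 7, which converts F5 into the enantiomeric boronic acid F6 alongside 11. In step 8 the catalyst should set (2S) in both series, so that 13 is formed together with the diastereomeric chromanone F7, which is removed by chromatography. The fallback comes back to the route at 13.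

Step 7. Hydrodebromination, and protodeboronation of the product in hot ethanolic acetate, may compete with borylation, and material may be lost in isolating the polar boronic acid. The fallback installs boron before the cycloaddition as a robust pinacol ester. It sets out from diene 4. Bromine–lithium exchange (n-BuLi, THF, −78 °C) and quenching with 2-isopropoxy-4,4,5,5-tetramethyl-1,3,2-dioxaborolane should give the dienyl arylboronate F8. The Diels–Alder reaction of F8 with 9 under the conditions of step 6 should give the adduct pinacol boronate F9. Oxidative removal of the pinacol (NaIO4, NH4OAc, acetone/H2O, rt) should then give the boronic acid, and the fallback comes back to the route at 11.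

**Further compounds**
F1 | step 8 | 5-[(1R,5S,6R)-5-[2,4-bis(methoxymethoxy)phenyl]-6-[2-hydroxy-4-(methoxymethoxy)benzoyl]-3-methylcyclohex-2-en-1-yl]-2,4-bis(methoxymethoxy)benzaldehyde | CC1=C[C@@H](c2cc(C=O)c(OCOC)cc2OCOC)[C@H](C(=O)c2ccc(OCOC)cc2O)[C@@H](c2ccc(OCOC)cc2OCOC)C1
F2 | step 8 | (2E)-3-{5-[(1R,5S,6R)-5-[2,4-bis(methoxymethoxy)phenyl]-6-[2-hydroxy-4-(methoxymethoxy)benzoyl]-3-methylcyclohex-2-en-1-yl]-2,4-bis(methoxymethoxy)phenyl}-1-[2-hydroxy-4-(methoxymethoxy)phenyl]prop-2-en-1-one | CC1=C[C@@H](c2cc(/C=C/C(=O)c3ccc(OCOC)cc3O)c(OCOC)cc2OCOC)[C@H](C(=O)c2ccc(OCOC)cc2O)[C@@H](c2ccc(OCOC)cc2OCOC)C1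
F3 | step 8 | hexa-MOM ether of guangsangon N, (2S)-7-(methoxymethoxy)chromanone | CC1=C[C@@H](c2cc([C@@H]3CC(=O)c4ccc(OCOC)cc4O3)c(OCOC)cc2OCOC)[C@H](C(=O)c2ccc(OCOC)cc2O)[C@@H](c2ccc(OCOC)cc2OCOC)C1
F4 | step 8 | (2R) epimer of F3 | CC1=C[C@@H](c2cc([C@H]3CC(=O)c4ccc(OCOC)cc4O3)c(OCOC)cc2OCOC)[C@H](C(=O)c2ccc(OCOC)cc2O)[C@@H](c2ccc(OCOC)cc2OCOC)C1
F5 | step 6 | enantiomer of 10, (1S,2S,6R) | CC1=C[C@H](c2cc(Br)c(OCOC)cc2OCOC)[C@@H](C(=O)c2ccc(OCOC)cc2O)[C@H](c2ccc(OCOC)cc2OCOC)C1
F6 | step 6 | enantiomer of 11, (1S,5R,6S) | CC1=C[C@H](c2cc(B(O)O)c(OCOC)cc2OCOC)[C@@H](C(=O)c2ccc(OCOC)cc2O)[C@H](c2ccc(OCOC)cc2OCOC)C1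
F7 | step 6 | diastereomer of 13, (2S)-chromanone on the (1S,5R,6S)-cyclohexene | CC1=C[C@H](c2cc([C@@H]3CC(=O)c4ccc(O)cc4O3)c(OCOC)cc2OCOC)[C@@H](C(=O)c2ccc(OCOC)cc2O)[C@H](c2ccc(OCOC)cc2OCOC)C1
F8 | step 7 | 2-{2,4-bis(methoxymethoxy)-5-[(1E)-3-methylbuta-1,3-dien-1-yl]phenyl}-4,4,5,5-tetramethyl-1,3,2-dioxaborolane | C=C(C)/C=C/c1cc(B2OC(C)(C)C(C)(C)O2)c(OCOC)cc1OCOC
F9 | step 7 | pinacol ester of 11 | CC1=C[C@@H](c2cc(B3OC(C)(C)C(C)(C)O3)c(OCOC)cc2OCOC)[C@H](C(=O)c2ccc(OCOC)cc2O)[C@@H](c2ccc(OCOC)cc2OCOC)C1
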